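- I had to decide when to stop the next flask: at the top of first product, or later, up to 6.0 d. The west run argued for stopping early, since its first product read 32.5% at 0.250 d and 3.4% at 5.00 d.

| flask | starting material | reagent | remark | time |
|---|---|---|---|---|
| east | 0.20 M | 0.13 M | run made earlier |  |
| west | 0.20 M | 0.20 M | run made earlier |  |
| north-west | 0.30 M | 0.26 M | run made earlier |  |
| flask | 0.20 M | 0.260 M |  | 6.0 d |

- east (time / d: first product / %, starting material / %): 0.0625: 9.2, 87.0; 0.125: 17.5, 79.2; 0.250: 25.3, 68.1; 0.625: 23.4, 49.0; 1.25: 17.7, 41.5; 2.50: 6.8, 36.1; 5.00: 3.9, 35.5
- west (time / d: first product / %, starting material / %): 0.0625: 15.9, 84.1; 0.125: 23.5, 68.7; 0.250: 32.5, 54.9; 0.625: 28.6, 33.6; 1.25: 19.2, 18.1; 2.50: 9.1, 11.2; 5.00: 3.4, 7.1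
- north-west (time / d: first product / %, starting material / %): 0.0625: 18.0, 79.0; 0.208: 30.2, 52.6; 0.625: 20.7, 29.0; 1.67: 8.0, 18.8; 5.00: 2.7, 13.6

(each reading ± 1 percentage point)



1. the moment within 6.0 d at which there is most first product
2. the amount of first product, in percent of the starting material charged, at that time

- First product tops out when its rate of making equals its rate of loss, so I divided one rate by the other and time dropped out. I assumed that making follows A times B, the concentrations of starting material and reagent, with reagent used one to one. I assumed that loss follows x squared, x being the starting material consumed. On those assumptions every top has the same balance number N, which is A times B divided by x squared.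
- The north-west reading at 0.208 d was that run's highest, and I took it as that run's top. There x read 0.142 M, so N read 0.919, and the share of consumed material standing as first product read 0.637.
- For the flask, that N gave x = 0.115 M, and that share gave a top of 36.8%. The rate constant read from the west run, 16.4 /M/d, put this x at 0.278 d, so I chose to stop the flask there.
- The forecast, reckoned separately, said 39% at 0.29 d, higher than my figure. On the loss it reasoned: “so I take second order in product”.
- The flask peaked at 36.3% at 0.270 d, so the forecast held.

    starting material + reagent → first product + released group (k = 0.710 /M/h)
    reagent + first product → bis adduct + released group (k = 0.0120 /M/h)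
    reagent + bis adduct → triple product + released group (k = 0.420 /M/h)
    first product + released group → side product (k = 1.40 /M/h)
    first product ⇌ isomer of the product (K = 0.120, k = 1.20 /h)

- At the best time the flask held 42.1% of its starting material and 55.2% of its reagent, which makes N 0.902, close to 0.919. I put the same N and share on the neighbour charged with 0.065 M of reagent, there the limiting reagent. It gave x = 0.0498 M and a top of 15.9%. That neighbour's top was 16.4%, and at 6.00 d it held 0% of its reagent and 67.6% of its starting material.

All runs are calculated for substances that don't exist, noise included.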